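The data stem from a simulated flask from invented constants; noise was put on by code.

Every electrophile charged had to stand somewhere, so in a strict one-to-one flask electrophile plus target would have read 100 percent, and I took that symmetric case as the zero of my scale.

| flask | electrophile | nucleophile | remark | time |
|---|---|---|---|---|
| alder | 6.7 mM | 9.5 mM | run made earlier |  |
| maple | 20 mM | 9.5 mM | run made earlier |  |
| green | 10 mM | 38.0 mM |  | 1.5 h |
| blue | 10 mM | 19.0 mM |  | 1.5 h |
| amber | 10 mM | 9.50 mM |  | 1.5 h |

| run | time / min | electrophile / % | target / % |
|---|---|---|---|
| alder | 4.00 | 16 | 49 |
| alder | 6.00 | 13 | 55 |
| alder | 10.0 | 12 | 56 |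
| alder | 15.0 | 7 | 62 |
| alder | 25.0 | 7 | 65 |
| alder | 40.0 | 6 | 65 |
| alder | 50.0 | 6 | 64 |
| maple | 4.00 | 51 | 26 |
| maple | 6.00 | 47 | 30 |
| maple | 10.0 | 45 | 29 |
| maple | 15.0 | 44 | 28 |
| maple | 25.0 | 41 | 33 |
| maple | 40.0 | 37 | 33 |
| maple | 50.0 | 37 | 34 |

(scatter of a reading: 2 percentage points)

- a reading or a percentage of target counts all its forms, free or not
- what has gone from electrophile into another species counts as reacted, even if it can come back
- a reading of electrophile is of its free form alone

- part of the electrophile that has reacted at the end, green
- part of the electrophile that has reacted at the end, blue
- part of the electrophile that has reacted at the end, amber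
- what raising the concentration of nucleophile from its lowest to its highest value here does to the part of the electrophile that has reacted (changes below 5 percentage points count as none) (it rises / it falls / no change)

At its last reading the alder run fell short of that zero by a gap of 30.0%, and the maple run by 29.0%. I ranked the time scales from these runs. Fastest was the loss of electrophile: alder fell to 16% by 4.00 min, a reading of about 1.51 min for its half-life. Next came the stop: alder's electrophile went from 7% at 25.0 min to 6% at 50.0 min, against a scatter of 2 percentage points. Slowest was maple's drift, from 41% at 25.0 min to 37% at 50.0 min. The asked 1.5 h is longer than that last reading, but that drift had not visibly ended, so I assumed no plateau: I reckoned from the last readings and expected free electrophile at the asked time to stand, if anything, lower.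

At the last readings I read the gap as a second electrophile held on a target, the idle adduct. A target reading includes the held form, so free target is the reading minus the gap. The pairing number, the gap divided by free target and free electrophile in concentration, read 2.19 mM⁻¹ in alder, with a wide error from the scatter on so small a reading. For amber I interpolated target linearly in the electrophile charged, which gave 4.91 mM. The pairing number then put 3.70 mM in the gap and left 1.39 mM of electrophile free, so my amber figure was 86.1% reacted.

The forecast gave 99% (96% to 100%) for green, 97% (93% to 99.5%) for blue and 88% (80% to 94%) for amber, a little above mine, and said of the trend: it rises. Its ground was: “This suggests a second product holding two electrophiles per nucleophile.”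

The flask gave >99.9% for green, 98.8% for blue and 90.9% for amber; from amber to green, it rises, by 9.1 points.

    nucleophile + acid set free ⇌ protonated nucleophile, settled at all times (K = 26000 M⁻¹)
    crystals ⇌ acid set free, rate k2*(cs2 - [acid set free]) while solid is left; crystals form when [acid set free] > cs2 (solubility = 3.40 mM, k = 3.00 min⁻¹)
    electrophile + nucleophile → acid set free + target (k = 69.0 M⁻¹ min⁻¹)
    electrophile + target ⇌ idle adduct, settled at all times (K = 1800 M⁻¹)
    nucleophile + target → over-reaction product (k = 2.70 M⁻¹ min⁻¹)

Amber ended with 9.1% of its electrophile free, 55.6% as target with the held form included, and 69.1% as idle adduct, which counts as two. From those target and adduct amounts the pairing number returns 7.47% free electrophile. A neighbour of amber charged with 4.0 mM of electrophile held 68.3% as target and 7.78% as idle adduct, for which the pairing number returns 0.689%, and that flask stood at 0.84%.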